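**Retrosynthetic overview**

1. Target 13 ⇐ cross-conjugated dienone 11: hydride adds 1,4 to the plain enone arm and the resulting enolate is C-allylated, so C6 is set last.
2. Dienone 11 ⇐ symmetric p-quinol 8 + CH2O: a hemiformal oxa-Michael addition onto one of the two equivalent enone arms, then dehydrogenation, closes the dioxole ring and fixes C7a.
3. p-Quinol 8 ⇐ phenol 6 by oxidative dearomatization with singlet oxygen.
4. Phenol 6 ⇐ (E)-stilbene 5 by asymmetric hydrogenation (sets C8); 5 ⇐ 4'-hydroxyacetophenone 2 + 3,4,5-trimethoxybenzyl chloride 1.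
5. Ring order: both benzene rings are bought; the phenol ring becomes the carbocycle of the target, and the 1,3-dioxole ring is then closed onto it.

Assumption: the sense of induction of the chiral catalysts in steps 2 and 4 is taken from the closest parent substrates; if the first run shows the opposite sense, the mirror-image catalyst is used.

**Route**

Step 1
Reactants: 1 5-(chloromethyl)-1,2,3-trimethoxybenzene; 2 1-(4-hydroxyphenyl)ethan-1-one (4'-hydroxyacetophenone)
Product: 5 4-[(E)-1-(3,4,5-trimethoxyphenyl)prop-1-en-2-yl]phenol, via benzylic Grignard reagent 3 (not isolated), via tertiary carbinol 4 (not isolated)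
Conditions: 1 (2.4 equiv), Mg turnings, 2-MeTHF, 0 °C; add 2, 0 → 50 °C; 1 M HCl work-up; then TsOH·H2O (5 mol %), toluene, 80 °C; recrystallise the E isomer
Reagents that add atoms: none
Why: Grignard 1,2-addition to the ketone (the first equivalent is spent on the phenol OH) followed by acid-catalysed E1 dehydration under thermodynamic control gives mainly the conjugated trisubstituted stilbene with the aryl groups trans, and the minor Z and terminal isomers are removed by crystallisation; no stereocentre is formed.

Step 2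
Reactants: 5 4-[(E)-1-(3,4,5-trimethoxyphenyl)prop-1-en-2-yl]phenol
Product: 6 4-[(2S)-1-(3,4,5-trimethoxyphenyl)propan-2-yl]phenol
Conditions: H2 (50 bar), [Ir(cod)(L)][B(C6H3-3,5-(CF3)2)4] (1 mol %), L = (R)-4-tert-butyl-2-[2-(di-o-tolylphosphanyl)phenyl]-4,5-dihydrooxazole, CH2Cl2, 25 °C
Reagents that add atoms: none
Why: Iridium N,P-ligand (Pfaltz-type) asymmetric hydrogenation of an (E)-α-methylstilbene, the benchmark substrate class for these catalysts (typically ≥97% ee), in which the chiral pocket selects the alkene face and so sets C8 as S; a free phenol carries no basic site that would poison the cationic catalyst.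

Step 3
Reactants: 6 4-[(2S)-1-(3,4,5-trimethoxyphenyl)propan-2-yl]phenol
Product: 8 4-hydroxy-4-[(2S)-1-(3,4,5-trimethoxyphenyl)propan-2-yl]cyclohexa-2,5-dien-1-one, via hydroperoxy dienone 7 (not isolated)
Conditions: KHSO5 (as the triple salt 2KHSO5·KHSO4·K2SO4), NaHCO3, MeCN/H2O, 25 °C; then Me2S
Reagents that add atoms: potassium peroxymonosulfate, [K+].[O-]S(=O)(=O)OO
Why: Oxidative dearomatization in which singlet oxygen generated from KHSO5 and bicarbonate adds para to the phenolate to give the p-peroxyquinol, which Me2S reduces to the p-quinol; this neutral pathway avoids a phenoxonium ion that the electron-rich trimethoxyphenyl ring could trap, C4 is not a stereocentre because the two enone arms are identical, and C8 is untouched.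

Step 4
Reactants: 8 4-hydroxy-4-[(2S)-1-(3,4,5-trimethoxyphenyl)propan-2-yl]cyclohexa-2,5-dien-1-one
Product: 11 (7aS)-7a-[(2S)-1-(3,4,5-trimethoxyphenyl)propan-2-yl]-1,3-benzodioxol-5(7aH)-one, via hemiformal 9 (not isolated), via cis-fused dioxolane enone 10 (not isolated)
Conditions: (CH2O)n (5 equiv), (R)-TRIP [(R)-3,3'-bis(2,4,6-triisopropylphenyl)-1,1'-binaphthyl-2,2'-diyl hydrogen phosphate] (10 mol %), ClCH2CH2Cl, 40 °C; evaporate; then IBX·4-methoxypyridine N-oxide (2.5 equiv), DMSO, 25 °C
Reagents that add atoms: formaldehyde (from paraformaldehyde), C=O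
Why: Proposed new method: a one-flask relay in which the chiral phosphoric acid forms the hemiformal at the tertiary OH and then, as a bifunctional hydrogen-bonding catalyst, directs its OH onto one of the two diastereotopic enone arms (5-exo oxa-Michael addition, cis fusion enforced by the five-membered ring), which fixes C7a, after which ligated IBX dehydrogenates the β-alkoxy ketone 10, which can enolise only toward C4, to the vinylogous ester at room temperature, removing the C3a centre but leaving C7a; the closest known reactions are the phosphoric-acid-catalysed acetalization/oxa-Michael desymmetrization of p-quinols and p-peroxyquinols with aldehydes and the IBX dehydrogenation of ketones to enones.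

Step 5
Reactants: 11 (7aS)-7a-[(2S)-1-(3,4,5-trimethoxyphenyl)propan-2-yl]-1,3-benzodioxol-5(7aH)-one
Product: 13 (6R,7aR)-6-(prop-2-en-1-yl)-7a-[(2S)-1-(3,4,5-trimethoxyphenyl)propan-2-yl]-7,7a-dihydro-1,3-benzodioxol-5(6H)-one, via lithium enolate 12 (not isolated)
Conditions: LiBH(s-Bu)3 (1.05 equiv), THF, −78 °C; then allyl bromide (3 equiv), DMPU, −78 → 0 °C
Reagents that add atoms: allyl bromide, C=CCBr
Why: Reductive alkylation of an enone (Ganem type): the bulky borohydride adds 1,4 to the plain enone arm only, since the other arm is a deactivated vinylogous ester (compare the selective reduction of the C1–C2 double bond of steroidal 1,4-dien-3-ones), and the regiodefined lithium enolate is allylated at C6 on the face opposite the pseudoaxial C7a side chain, which places allyl trans to that chain and equatorial, also the thermodynamically preferred epimer, so C6 is R.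

**Compound list**

1 | 5-(chloromethyl)-1,2,3-trimethoxybenzene (3,4,5-trimethoxybenzyl chloride) | COc1cc(CCl)cc(OC)c1OC | starting material
2 | 1-(4-hydroxyphenyl)ethan-1-one (4'-hydroxyacetophenone) | CC(=O)c1ccc(O)cc1 | starting material
3 | (3,4,5-trimethoxybenzyl)magnesium chloride | COc1cc(C[Mg]Cl)cc(OC)c1OC | intermediate
4 | 4-[2-hydroxy-1-(3,4,5-trimethoxyphenyl)propan-2-yl]phenol (racemic) | CC(O)(Cc1cc(OC)c(OC)c(OC)c1)c1ccc(O)cc1 | intermediate
5 | 4-[(E)-1-(3,4,5-trimethoxyphenyl)prop-1-en-2-yl]phenol | C/C(=C\c1cc(OC)c(OC)c(OC)c1)c1ccc(O)cc1 | intermediate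
6 | 4-[(2S)-1-(3,4,5-trimethoxyphenyl)propan-2-yl]phenol | Oc1ccc(cc1)[C@@H](C)Cc1cc(OC)c(OC)c(OC)c1 | intermediate
7 | 4-hydroperoxy-4-[(2S)-1-(3,4,5-trimethoxyphenyl)propan-2-yl]cyclohexa-2,5-dien-1-one | O=C1C=CC(OO)([C@@H](C)Cc2cc(OC)c(OC)c(OC)c2)C=C1 | intermediate
8 | 4-hydroxy-4-[(2S)-1-(3,4,5-trimethoxyphenyl)propan-2-yl]cyclohexa-2,5-dien-1-one | O=C1C=CC(O)([C@@H](C)Cc2cc(OC)c(OC)c(OC)c2)C=C1 | intermediate
9 | 4-(hydroxymethoxy)-4-[(2S)-1-(3,4,5-trimethoxyphenyl)propan-2-yl]cyclohexa-2,5-dien-1-one | O=C1C=CC(OCO)([C@@H](C)Cc2cc(OC)c(OC)c(OC)c2)C=C1 | intermediate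
10 | (3aR,7aS)-7a-[(2S)-1-(3,4,5-trimethoxyphenyl)propan-2-yl]-3a,7a-dihydro-1,3-benzodioxol-5(4H)-one (cis-fused) | O=C1C=C[C@]2([C@@H](C)Cc3cc(OC)c(OC)c(OC)c3)OCO[C@@H]2C1 | intermediate
11 | (7aS)-7a-[(2S)-1-(3,4,5-trimethoxyphenyl)propan-2-yl]-1,3-benzodioxol-5(7aH)-one | O=C1C=C[C@]2([C@@H](C)Cc3cc(OC)c(OC)c(OC)c3)OCOC2=C1 | intermediate
12 | lithium (7aR)-7a-[(2S)-1-(3,4,5-trimethoxyphenyl)propan-2-yl]-7,7a-dihydro-1,3-benzodioxol-5-olate | [Li]OC1=CC[C@]2([C@@H](C)Cc3cc(OC)c(OC)c(OC)c3)OCOC2=C1 | intermediate
13 | (6R,7aR)-6-(prop-2-en-1-yl)-7a-[(2S)-1-(3,4,5-trimethoxyphenyl)propan-2-yl]-7,7a-dihydro-1,3-benzodioxol-5(6H)-one | C=CC[C@@H]1C[C@]2([C@@H](C)Cc3cc(OC)c(OC)c(OC)c3)OCOC2=CC1=O | target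

The C7a descriptor changes from S in 10 and 11 to R in 12 and 13 only because C7 changes from sp2 to sp3 and drops below C8 in priority; the geometry is the same throughout.

**Step count and risks**

Total steps: 5. Longest linear sequence: 5 (1 and 2 → 5 → 6 → 8 → 11 → 13).

Steps most likely to fail:

Step 4 (desymmetrization and dehydrogenation in one flask). The chiral acid must override any bias from the neighbouring C8 centre with a hemiformal as small as that of formaldehyde, and the oxa-Michael adduct could partly revert during the oxidation stage, which would erode the C7a ratio. The fallback sets out from 8 and gives up catalyst control. Cyclisation with paraformaldehyde and diphenyl phosphate (10 mol %) gives 10 together with the (3aS,7aR)-dioxolane diastereomer F3. The two are true diastereomers because of C8 and are separated by chromatography. F3 is returned to 8 with DBU in wet MeCN by retro-oxa-Michael reaction and loss of formaldehyde. Isolated 10 is soft-enolised (TMSOTf, Et3N, CH2Cl2, 0 °C) to the trimethylsilyl dienol ether F4 and oxidised with Pd(OAc)2 in MeCN (Saegusa–Ito), which comes back to the route at 11.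

Step 5 (reductive allylation). Possible problems are 1,2-reduction of the dienone carbonyl, proton transfer and double allylation of the enolate. The fallback sets out from 11 and separates reduction from C–C bond formation. Copper hydride conjugate reduction with [(Ph3P)CuH]6 (5 mol %) and PhMe2SiH in toluene gives the dimethyl(phenyl)silyl enol ether F5. Palladium-catalysed allylation of F5 with allyl methyl carbonate (Pd2(dba)3, dppe, THF, 65 °C, Tsuji type) delivers one allyl group regiospecifically, again anti to the axial side chain, and comes back to the route at 13.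

Step 2 (hydrogenation of the free phenol). The acidic OH may slow the iridium catalyst or lower the ee. The fallback sets out from 5, which is acetylated (Ac2O, pyridine) to the aryl acetate F1. F1 is hydrogenated with the same iridium complex, for which aryl acetates are proven substrates, to the saturated (S)-acetate F2. Methanolysis (K2CO3, MeOH) comes back to the route at 6.

**Further compounds**

F1 | step 2 | 4-[(E)-1-(3,4,5-trimethoxyphenyl)prop-1-en-2-yl]phenyl acetate | CC(=O)Oc1ccc(cc1)/C(C)=C/c1cc(OC)c(OC)c(OC)c1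
F2 | step 2 | 4-[(2S)-1-(3,4,5-trimethoxyphenyl)propan-2-yl]phenyl acetate | CC(=O)Oc1ccc(cc1)[C@@H](C)Cc1cc(OC)c(OC)c(OC)c1
F3 | step 4 | (3aS,7aR)-7a-[(2S)-1-(3,4,5-trimethoxyphenyl)propan-2-yl]-3a,7a-dihydro-1,3-benzodioxol-5(4H)-one | O=C1C=C[C@@]2([C@@H](C)Cc3cc(OC)c(OC)c(OC)c3)OCO[C@H]2C1
F4 | step 4 | trimethyl{[(3aR,7aS)-7a-[(2S)-1-(3,4,5-trimethoxyphenyl)propan-2-yl]-3a,7a-dihydro-1,3-benzodioxol-5-yl]oxy}silane | C[Si](C)(C)OC1=C[C@H]2OCO[C@@]2([C@@H](C)Cc3cc(OC)c(OC)c(OC)c3)C=C1
F5 | step 5 | dimethyl(phenyl){[(7aR)-7a-[(2S)-1-(3,4,5-trimethoxyphenyl)propan-2-yl]-7,7a-dihydro-1,3-benzodioxol-5-yl]oxy}silane | C[Si](C)(c1ccccc1)OC1=CC[C@]2([C@@H](C)Cc3cc(OC)c(OC)c(OC)c3)OCOC2=C1
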